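**Retrosynthetic overview**

- The strategy rests on the hexasubstituted benzene ring of 15. Numbered C1 (CH2–N of the lactam), C2 (Br), C3 (OH), C4 (OH), C5 (Br), C6 (Br), it divides into the two oxygen-bearing carbons C3/C4 (a two-carbon enediol unit) and the four-carbon run C2–C1–C6–C5, which carries all three bromines and the side chain.
- 15 ⇐ catechol carbonate 14 (hydrolysis) ⇐ cis-dihydro carbonate 13 (dehydrogenation).
- 13 ⇐ thiophene 1,1-dioxide 10 + vinylene carbonate 11: a (4+2) cycloaddition forms C2–C3 and C5–C4, and SO2 is expelled.
- 10 ⇐ thiophene 8 (S-oxidation) ⇐ thenyl bromide 5 + pyrrolidin-2-one 6 ⇐ 3-methylthiophene 1 (ring bromination, then side-chain bromination).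
- Ring order: the thiophene and lactam rings are bought. The benzene ring is the only ring built; its four brominated or alkylated carbons are the thiophene carbons after sulfur is excised.

Key step: step 5

Remark on the chemistry: the target is achiral, so 12 and 13 are made as racemates with one enantiomer drawn. 12 is drawn as the endo adduct, although either bridge orientation leads to 13.

**Route**

Step 1
Reactants: 1 3-methylthiophene
Product: 4 2,3,5-tribromo-4-methylthiophene, via 2-bromo-3-methylthiophene 2 (not isolated), via 2,5-dibromo-3-methylthiophene 3 (not isolated)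
Conditions: Br2 (3.3 equiv), AcOH, rt → 70 °C, dark
Reagents that add atoms: bromine, BrBr
Why: Electrophilic aromatic bromination of the π-rich thiophene fills its three free ring positions in the order C2, C5, C4 (passing through 2 and 3), while the methyl group is untouched under ionic conditions in the dark.

Step 2
Reactants: 4 2,3,5-tribromo-4-methylthiophene
Product: 5 2,3,5-tribromo-4-(bromomethyl)thiophene
Conditions: NBS (1.0 equiv), AIBN (5 mol %), PhCF3, 85 °C
Reagents that add atoms: N-bromosuccinimide, O=C1CCC(=O)N1Br
Why: Wohl–Ziegler radical bromination: the methyl hydrogens are the only sp3 C–H bonds, the thenyl radical is stabilised by the ring, and no excess of N-bromosuccinimide is used, which limits the dibromomethyl by-product.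

Step 3
Reactants: 5 2,3,5-tribromo-4-(bromomethyl)thiophene; 6 pyrrolidin-2-one
Product: 8 1-[(2,4,5-tribromothiophen-3-yl)methyl]pyrrolidin-2-one, via sodium 2-oxopyrrolidin-1-ide 7 (not isolated)
Conditions: 6 (1.1 equiv), NaH (1.1 equiv), THF/DMF, 0 °C; then 5, 0 °C → rt
Reagents that add atoms: none
Why: SN2 N-alkylation of the sodium lactamate 7 by a primary thenylic bromide, which is far more electrophilic than the three ring C–Br bonds, so only the exocyclic bromide is displaced, and the sodium salt in a polar aprotic medium alkylates on nitrogen.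

Step 4
Reactants: 8 1-[(2,4,5-tribromothiophen-3-yl)methyl]pyrrolidin-2-one
Product: 10 2,3,5-tribromo-4-[(2-oxopyrrolidin-1-yl)methyl]thiophene 1,1-dioxide, via tribromothiophene 1-oxide 9 (not isolated)
Conditions: (CF3CO)2O, urea·H2O2 (excess), CH2Cl2, 0 °C → rt
Reagents that add atoms: peroxytrifluoroacetic acid, OOC(=O)C(F)(F)F (made in the flask from trifluoroacetic anhydride, O=C(OC(=O)C(F)(F)F)C(F)(F)F, and urea–hydrogen peroxide, NC(N)=O.OO)
Why: Electrophilic S-oxidation with peroxytrifluoroacetic acid, the oxidant used for polyhalogenated thiophenes whose sulfur is too electron-poor for weaker peracids; sulfoxide 9 is oxidised faster than 8 and so should not accumulate, the fully substituted dioxide resists self-cycloaddition, and the tertiary lactam is inert to peracid.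

Step 5
Reactants: 10 2,3,5-tribromo-4-[(2-oxopyrrolidin-1-yl)methyl]thiophene 1,1-dioxide; 11 vinylene carbonate (1,3-dioxol-2-one)
Product: 13 cis-4,5,7-tribromo-6-[(2-oxopyrrolidin-1-yl)methyl]-3a,7a-dihydro-1,3-benzodioxol-2-one (racemic), via bridged sulfone cycloadduct 12 (not isolated)
Conditions: 11 (6 equiv), BHT (cat.), PhMe, 100 °C, sealed tube, Ar
Reagents that add atoms: none
Why: The s-cis diene held in the ring of 10 (C2=C3–C4=C5 of the sulfone) adds through its two α-carbons to the C=C bond of 11 in a concerted (4+2) cycloaddition, giving the 7-thiabicyclo[2.2.1]hept-2-ene 7,7-dioxide 12, whose one-atom bridge leaves as SO2 in a cheletropic extrusion that returns a cyclohexa-1,3-diene. The closest known reaction type is the cycloaddition of tetrahalothiophene 1,1-dioxides to alkenes with spontaneous loss of SO2 to give halogenated cyclohexa-1,3-dienes, and vinylene carbonate is an established two-carbon enediol dienophile towards electron-poor cyclic dienes. The six-membered carbocycle is closed by intermolecular cycloaddition that forms both new C–C bonds (target C2–C3 and C5–C4) at once; no other ring is formed, and the five-membered sulfone ring is opened by the extrusion. The two new sp3 centres C3a and C7a are cis because the alkene geometry is locked in the five-membered carbonate ring and the addition is suprafacial on the dienophile; the product is racemic and the endo or exo sense of 12 is erased with the bridge. No regiochemistry arises from the symmetric dienophile; the step needs cycloaddition to outrun diene self-dimerisation and dienophile polymerisation, which the fully substituted bromine-shielded diene, the excess of 11 and BHT should secure, and it needs both C–O bonds to survive, which the base-free medium and a temperature well below that of [1,5]-hydrogen shifts should secure.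

Step 6
Reactants: 13 cis-4,5,7-tribromo-6-[(2-oxopyrrolidin-1-yl)methyl]-3a,7a-dihydro-1,3-benzodioxol-2-one
Product: 14 4,5,7-tribromo-6-[(2-oxopyrrolidin-1-yl)methyl]-1,3-benzodioxol-2-one
Conditions: DDQ (1.3 equiv), PhCl, 90 °C
Reagents that add atoms: none
Why: DDQ dehydrogenation of a cyclohexa-1,3-diene: hydride abstraction from an allylic, oxygen-bearing ring C–H and loss of the neighbouring proton give the arene with both C–O bonds intact, since the neutral base-free medium and the poor leaving-group ability of the cyclic carbonate disfavour elimination to a monophenol; both stereocentres are erased here.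

Step 7
Reactants: 14 4,5,7-tribromo-6-[(2-oxopyrrolidin-1-yl)methyl]-1,3-benzodioxol-2-one
Product: 15 1-[(2,3,6-tribromo-4,5-dihydroxyphenyl)methyl]pyrrolidin-2-one
Conditions: NaHCO3, THF/H2O (degassed), rt, Ar; then 1 M HCl
Reagents that add atoms: none
Why: Hydrolysis of a cyclic aryl carbonate: the tribromocatecholate is a good leaving group, so bicarbonate-buffered water should cleave the carbonate at room temperature with loss of CO2 while the lactam is untouched, and exclusion of air prevents oxidation of the catecholate to the ortho-quinone.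

**Compound list**

1 | 3-methylthiophene | Cc1ccsc1 | starting material
2 | 2-bromo-3-methylthiophene | Cc1ccsc1Br | intermediate (not isolated)
3 | 2,5-dibromo-3-methylthiophene | Cc1cc(Br)sc1Br | intermediate (not isolated)
4 | 2,3,5-tribromo-4-methylthiophene | Cc1c(Br)sc(Br)c1Br | intermediate
5 | 2,3,5-tribromo-4-(bromomethyl)thiophene | BrCc1c(Br)sc(Br)c1Br | intermediate
6 | pyrrolidin-2-one | O=C1CCCN1 | starting material
7 | sodium 2-oxopyrrolidin-1-ide | O=C1CCC[N-]1.[Na+] | intermediate (not isolated)
8 | 1-[(2,4,5-tribromothiophen-3-yl)methyl]pyrrolidin-2-one | O=C1CCCN1Cc1c(Br)sc(Br)c1Br | intermediate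
9 | 2,3,5-tribromo-4-[(2-oxopyrrolidin-1-yl)methyl]thiophene 1-oxide (racemic, configurationally labile at sulfur) | O=C1CCCN1CC1=C(Br)S(=O)C(Br)=C1Br | intermediate (not isolated)
10 | 2,3,5-tribromo-4-[(2-oxopyrrolidin-1-yl)methyl]thiophene 1,1-dioxide | O=C1CCCN1CC1=C(Br)S(=O)(=O)C(Br)=C1Br | intermediate
11 | vinylene carbonate (1,3-dioxol-2-one) | O=C1OC=CO1 | starting material
12 | endo-4,5,7-tribromo-6-[(2-oxopyrrolidin-1-yl)methyl]-3a,4,7,7a-tetrahydro-4,7-epithio-1,3-benzodioxol-2-one 8,8-dioxide (carbonate ring on the face of the C5=C6 bond, racemic) | O=C1O[C@@H]2[C@H](O1)[C@]3(Br)C(Br)=C(CN4CCCC4=O)[C@@]2(Br)S3(=O)=O | intermediate (not isolated)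
13 | cis-4,5,7-tribromo-6-[(2-oxopyrrolidin-1-yl)methyl]-3a,7a-dihydro-1,3-benzodioxol-2-one (racemic) | O=C1O[C@@H]2C(Br)=C(CN3CCCC3=O)C(Br)=C(Br)[C@@H]2O1 | intermediate
14 | 4,5,7-tribromo-6-[(2-oxopyrrolidin-1-yl)methyl]-1,3-benzodioxol-2-one | O=C1Oc2c(Br)c(CN3CCCC3=O)c(Br)c(Br)c2O1 | intermediate
15 | 1-[(2,3,6-tribromo-4,5-dihydroxyphenyl)methyl]pyrrolidin-2-one | O=C1CCCN1Cc1c(Br)c(O)c(O)c(Br)c1Br | target

**Step count**

Total: 7 steps. Longest linear sequence: 7 steps (1 → 15); 6 and 11 are purchased and enter at steps 3 and 5.

**Steps most likely to fail**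

Step 5. Vinylene carbonate is only a weakly donating alkene, so the cycloaddition may be slow enough that thermal decomposition of the diene or polymerisation of the dienophile outruns adduct formation. The fallback sets out from 10 and replaces the dienophile by the electron-rich enediol ether 2,3-dihydro-1,4-dioxine (toluene, 40–60 °C). Its polarity-matched cycloaddition should give the bridged sulfone endo-5,6,8-tribromo-7-[(2-oxopyrrolidin-1-yl)methyl]-2,3,4a,5,8,8a-hexahydro-5,8-epithio-1,4-benzodioxine 9,9-dioxide F1. Loss of sulfur dioxide would then give cis-5,6,8-tribromo-7-[(2-oxopyrrolidin-1-yl)methyl]-2,3,4a,8a-tetrahydro-1,4-benzodioxine F2. DDQ dehydrogenation would give 1-[(5,7,8-tribromo-2,3-dihydro-1,4-benzodioxin-6-yl)methyl]pyrrolidin-2-one F3. Excess BBr3 in CH2Cl2 would then cleave both O–CH2 bonds, the ethylene bridge leaving as 1,2-dibromoethane, and the route is rejoined at 15.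

Step 6. Hydride abstraction from the electron-poor tribrominated diene may be too slow, and on prolonged heating a ring C–O bond may be lost instead, giving aromatisation by elimination to a monophenol. The fallback sets out from 13 and aromatises by radical bromination and dehydrobromination instead of hydride transfer. N-Bromosuccinimide with a trace of dibenzoyl peroxide (PhCF3, 80 °C) should abstract a ring C–H to a cyclohexadienyl radical. Bromine transfer would give the tertiary allylic bromide cis-3a,4,6,7-tetrabromo-5-[(2-oxopyrrolidin-1-yl)methyl]-3a,7a-dihydro-1,3-benzodioxol-2-one F4 (or an allylic isomer), which loses hydrogen bromide across the ring fusion and rejoins the route at 14.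

Step 4. S-oxidation of the deactivated tribromothiophene may stay incomplete, or the ring may be degraded oxidatively, so that no diene is available. The fallback uses known arene chemistry and sets out from 6 through its sodium salt 7. Alkylation with commercial 3,4-dimethoxybenzyl chloride would give 1-[(3,4-dimethoxyphenyl)methyl]pyrrolidin-2-one F5. BBr3 demethylation would give 1-[(3,4-dihydroxyphenyl)methyl]pyrrolidin-2-one F6. Bromine (3 equiv) in acetic acid would then fill the three free ring positions, each ortho or para to a hydroxyl group, and arrive at 15.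

**Further compounds**

F1 | step 5 | endo-5,6,8-tribromo-7-[(2-oxopyrrolidin-1-yl)methyl]-2,3,4a,5,8,8a-hexahydro-5,8-epithio-1,4-benzodioxine 9,9-dioxide (racemic) | C1CO[C@@H]2[C@H](O1)[C@]3(Br)C(Br)=C(CN4CCCC4=O)[C@@]2(Br)S3(=O)=O
F2 | step 5 | cis-5,6,8-tribromo-7-[(2-oxopyrrolidin-1-yl)methyl]-2,3,4a,8a-tetrahydro-1,4-benzodioxine (racemic) | C1CO[C@@H]2C(Br)=C(CN3CCCC3=O)C(Br)=C(Br)[C@@H]2O1
F3 | step 5 | 1-[(5,7,8-tribromo-2,3-dihydro-1,4-benzodioxin-6-yl)methyl]pyrrolidin-2-one | O=C1CCCN1Cc1c(Br)c2OCCOc2c(Br)c1Br
F4 | step 6 | cis-3a,4,6,7-tetrabromo-5-[(2-oxopyrrolidin-1-yl)methyl]-3a,7a-dihydro-1,3-benzodioxol-2-one (racemic) | O=C1O[C@]2(Br)C(Br)=C(CN3CCCC3=O)C(Br)=C(Br)[C@@H]2O1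
F5 | step 4 | 1-[(3,4-dimethoxyphenyl)methyl]pyrrolidin-2-one | COc1ccc(CN2CCCC2=O)cc1OC
F6 | step 4 | 1-[(3,4-dihydroxyphenyl)methyl]pyrrolidin-2-one | O=C1CCCN1Cc1ccc(O)c(O)c1
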